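Readings and results come from a simulation on assumed constants; noise was put on by code.

Does the charge of free base change how much electrophile has reacted at 8.0 h, when the nucleophile has to come out of a solid?

| setting | south-west | alder | maple | oak |
|---|---|---|---|---|
| electrophile | 0.057 M | 0.038 M | 0.038 M | 0.038 M |
| free base | 0.038 M (fed, over 25 min) | 0.0570 M (fed, over 25 min) | 0.0850 M (fed, over 25 min) | 0.0380 M (fed, over 25 min) |
| solid nucleophile | 0.114 M | 0.114 M | 0.114 M | 0.114 M |
| remark | run made earlier; the fed solution adds 0.20 times the starting volume | the fed solution adds 0.20 times the starting volume | the fed solution adds 0.20 times the starting volume | the fed solution adds 0.20 times the starting volume |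
| time |  | 8.0 h | 8.0 h | 8.0 h |

south-west run (percent of the electrophile charged)

| time / h | electrophile / % | product / % |
|---|---|---|
| 0.417 | 99.0 | 0.6 |
| 0.667 | 100.4 | 0.2 |
| 1.33 | 98.8 | 0.3 |
| 2.50 | 96.9 | 4.3 |
| 5.00 | 89.7 | 9.9 |

(scatter of a reading: 0.5 percentage points)

1. part of the electrophile that has reacted at the end, alder
2. part of the electrophile that has reacted at the end, maple
3. part of the electrophile that has reacted at the end, oak
4. what raising the concentration of free base from its lowest to its highest value here does to the part of the electrophile that has reacted (changes below 5 percentage points count as none) (it falls / it rises / no change)

- charges are per starting volume, the dose included; the dosed solution carries all of it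
- as a solid, counted per litre of solution: solid nucleophile
- what may be going on: electrophile + nucleophile -> acid set free + product; nucleophile + acid set free <-> protonated nucleophile; acid set free + free base <-> salt of the base; solid nucleophile <-> nucleophile
- at the start none of the solid nucleophile is in solution
- no earlier run changes the charge of free base; that part of a forecast is a guess

Between 2.50 h and 5.00 h the south-west run makes product at a molar pace, per starting volume, of 0.00128 M h⁻¹, a zero-order reading whose straight line, run back, meets zero product at about 0.580 h. An own reckoning carries this pace unchanged to 8.0 h, although the new flasks are charged with less electrophile than the south-west run, and gets 0.00947 M of product with as much acid released, bound forms counted, an amount that is 24.9% of the electrophile in each new flask and a quarter of the free base in oak, so each new flask holds more base than the acid reckoned, and the reckoning expects no change with base.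

The forecast gives 19% for alder, 19% for maple and 19% for oak, lower than that reckoned share, and no change, remarking: “Extra base should change little, though this is a guess because no earlier run varied it.”

The flasks give 21.4% in alder, 21.5% in maple and 21.2% in oak, a move of 0.37 percentage points from the lowest to the highest charge of free base, which is smaller than the 5 points that counts as a change, so the answer is no change, and the forecast stands within its margins.

    electrophile + nucleophile → acid set free + product (k = 13.0 M⁻¹ h⁻¹)
    nucleophile + acid set free ⇌ protonated nucleophile, settled at all times (K = 7100 M⁻¹)
    acid set free + free base ⇌ salt of the base, settled at all times (K = 12000 M⁻¹)
    solid nucleophile ⇌ nucleophile, rate k4*(cs4 - [nucleophile]) while solid is left; crystals form when [nucleophile] > cs4 (solubility = 17.0 mM, k = 0.0880 h⁻¹)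

Alder's answer stays within 5 points of itself for free base from at least 0.0071 M up to at least 0.46 M, but it has moved that far at 0.0232 M and at 0.0604 M of electrophile, the other amounts and the time held, so a figure of 19% for alder would come into doubt with the electrophile charge at such a value. With all the reckoned acid placed on the base, the pace reckons 75.1% of oak's free base still free at the end, and oak holds 80.3%.

For maple read at 30 h, the pace reckons 0.0377 M of product with as much acid released, an amount that is 98.9% of the electrophile and, placed wholly on the base, leaves 55.8% of the free base. That flask gives 79.9% reacted and 67% of the free base left.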